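## Retrosynthetic overview

- The strategy rests on benzo ring E of the benzofuran (C3a'–C4'–C5'–C6'–C7'–C7a'): its oxygen sits at C7', next to the fusion carbon C7a' that carries the furan oxygen, the hydroxypropyl chain sits at C5' (meta to that oxygen), and C4' and C6' are unsubstituted. This is the pattern left when a ketene carbon closes onto the α-carbon of a 3-alkenylfuran.
- Ring E is made last. Cutting C7'–C7a' (6π closure) and C5'–C6' (Wolff shift) leads back to a (Z)-furyl-enone diazoketone in which ring D is still a simple 2-aryl-4-alkenylfuran.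
- The diazoketone comes from a 2-aryl-4-formylfuran by Z-selective Still–Gennari olefination with a phosphonate that already carries the silyloxypropyl chain, then ester cleavage and acylation of diazomethane. The formylfuran comes from Suzuki coupling of the 5-bromo-dihydrobenzofuran core with (4-formylfuran-2-yl)boronic acid.
- The trans (2S,3R) core (rings A, B, C) comes from an Evans syn-aldol between an arylacetyl oxazolidinone (from 5-bromo-o-vanillin by one-carbon homologation) and O-silyl vanillin, followed by reductive auxiliary removal and acid-mediated phenol cyclisation.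
- Ring order: rings A, B and D are bought as vanillin, 5-bromo-o-vanillin and the furylboronic acid; ring C is closed in step 9 and ring E in step 16.

Key step: step 16

Remark (assumption): the target is read as the trans (2S,3R) isomer. Rings are lettered A (guaiacyl ring), B and C (benzene and dihydrofuran rings of the dihydrobenzofuran), D and E (furan and benzene rings of the benzofuran, primed locants). The furylboronic acid, the bis(trifluoroethyl) phosphonoacetate and the silyloxypropyl iodide are taken as purchased.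

Abbreviations used in names: TBSO = (tert-butyldimethylsilyl)oxy; ArA = 3-methoxy-4-[(triisopropylsilyl)oxy]phenyl; ArB = 2-(allyloxy)-5-bromo-3-methoxyphenyl; DHB = (2S,3R)-3-[(TBSO)methyl]-7-methoxy-2-(ArA)-2,3-dihydro-1-benzofuran-5-yl.

## Route

Step 1
Reactants: 1 vanillin (4-hydroxy-3-methoxybenzaldehyde)
Product: 2 3-methoxy-4-[(triisopropylsilyl)oxy]benzaldehyde
Conditions: TIPSCl, imidazole, DMF, rt
Reagents that add atoms: triisopropylsilyl chloride CC(C)[Si](Cl)(C(C)C)C(C)C
Why: Imidazole-promoted silylation of the phenol installs a bulky silyl ether that should survive the acidic cyclisation and the basic coupling steps and fall to fluoride at the end.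

Step 2
Reactants: 3 5-bromo-2-hydroxy-3-methoxybenzaldehyde
Product: 4 2-(allyloxy)-5-bromo-3-methoxybenzaldehyde
Conditions: allyl bromide, K2CO3, DMF, rt
Reagents that add atoms: allyl bromide C=CCBr
Why: Williamson etherification of the phenoxide; the allyl group tolerates the acid and base of the next steps and can later be removed with zerovalent palladium without touching the aryl bromide.

Step 3
Reactants: 4 2-(allyloxy)-5-bromo-3-methoxybenzaldehyde
Product: 5 1-(allyloxy)-4-bromo-2-methoxy-6-[2-(methylsulfanyl)-2-(methylsulfinyl)ethenyl]benzene (alkene isomers; racemic at sulfur)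
Conditions: MeS(O)CH2SMe, PhCH2NMe3 OH (cat., 40% in MeOH), THF, reflux
Reagents that add atoms: methyl (methylsulfanyl)methyl sulfoxide CSCS(C)=O
Why: Knoevenagel-type condensation of the aldehyde with the acidic methylene of the dithioacetal S-oxide gives a ketene dithioacetal monoxide, a masked arylacetic acid in which both alkene isomers serve equally.

Step 4
Reactants: 5 1-(allyloxy)-4-bromo-2-methoxy-6-[2-(methylsulfanyl)-2-(methylsulfinyl)ethenyl]benzene
Product: 7 2-[2-(allyloxy)-5-bromo-3-methoxyphenyl]acetic acid, via ethyl ester 6 (not isolated)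
Conditions: HCl, EtOH, rt; then aq NaOH, THF, rt; then aq HCl to pH 2
Reagents that add atoms: ethanol CCO (held only by intermediate 6); sodium hydroxide [Na+].[OH-]
Why: Acid-mediated ethanolysis of the ketene dithioacetal S-oxide (C-protonation, ethanol addition, loss of both sulfur groups) should give the ethyl arylacetate, which is saponified in the same flask; the allyl ether and aryl bromide are inert to both stages.

Step 5
Reactants: 7 2-[2-(allyloxy)-5-bromo-3-methoxyphenyl]acetic acid; 8 (4S)-4-benzyl-1,3-oxazolidin-2-one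
Product: 10 (4S)-3-[2-(ArB)acetyl]-4-benzyl-1,3-oxazolidin-2-one, via mixed pivalic anhydride 9 (not isolated)
Conditions: PivCl, Et3N, THF, −20 °C; then 8, LiCl, −20 °C → rt
Reagents that add atoms: pivaloyl chloride CC(C)(C)C(Cl)=O (held only by intermediate 9)
Why: N-Acylation of the oxazolidinone through the mixed pivalic anhydride, where LiCl activates the auxiliary and attack occurs at the less hindered arylacetyl carbonyl.

Step 6
Reactants: 10 (4S)-3-[2-(ArB)acetyl]-4-benzyl-1,3-oxazolidin-2-one; 2 3-methoxy-4-[(triisopropylsilyl)oxy]benzaldehyde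
Product: 12 (4S)-3-[(2S,3S)-2-(ArB)-3-hydroxy-3-(ArA)propanoyl]-4-benzyl-1,3-oxazolidin-2-one, via Z-boron enolate 11 (not isolated)
Conditions: Bu2BOTf, iPr2NEt, CH2Cl2, 0 °C; then 2, −78 → 0 °C; then pH 7 buffer, MeOH, 30% H2O2, 0 °C
Reagents that add atoms: dibutylboron triflate CCCCB(CCCC)OS(=O)(=O)C(F)(F)F (held only by intermediate 11)
Why: Evans syn-aldol reaction in which the Z-boron enolate reacts through a chair Zimmerman–Traxler transition state and the benzyl group of the (4S)-auxiliary blocks one enolate face, so the α-carbon (later C3 of ring C) and the carbinol carbon should both be set as S, as with the propionyl analogue and benzaldehyde.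

Step 7
Reactants: 12 (4S)-3-[(2S,3S)-2-(ArB)-3-hydroxy-3-(ArA)propanoyl]-4-benzyl-1,3-oxazolidin-2-one
Product: 13 (1S,2R)-2-(ArB)-1-(ArA)propane-1,3-diol
Conditions: LiBH4, MeOH (1 equiv), THF, 0 °C
Reagents that add atoms: none
Why: Reductive cleavage of the imide by hydride attack at the exocyclic carbonyl releases the primary alcohol and the auxiliary without touching either stereocentre (the descriptor at C2 changes only because CH2OH replaces the acyl group in the priority order).

Step 8
Reactants: 13 (1S,2R)-2-(ArB)-1-(ArA)propane-1,3-diol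
Product: 14 (1S,2R)-2-(5-bromo-2-hydroxy-3-methoxyphenyl)-1-(ArA)propane-1,3-diol
Conditions: Pd(PPh3)4 (5 mol%), morpholine, THF, rt
Reagents that add atoms: none
Why: Tsuji–Trost deallylation in which zerovalent palladium ionises the aryl allyl ether to a π-allyl complex that morpholine captures; at room temperature the electron-rich aryl bromide should not undergo oxidative addition.

Step 9
Reactants: 14 (1S,2R)-2-(5-bromo-2-hydroxy-3-methoxyphenyl)-1-(ArA)propane-1,3-diol
Product: 15 [(2S,3R)-5-bromo-7-methoxy-2-(ArA)-2,3-dihydro-1-benzofuran-3-yl]methanol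
Conditions: TsOH·H2O (10 mol%), CH2Cl2, 0 °C, short reaction time
Reagents that add atoms: none
Why: Acid-catalysed SN1 cyclodehydration in which the para-silyloxybenzylic cation is captured 5-exo by the neighbouring phenol faster than it can lose a proton; the aryl group takes the face opposite the CH2OH group at C3 (fixed as R in step 6), so the trans (2S) configuration at C2 should result, the trans ring also being the more stable one.

Step 10
Reactants: 15 [(2S,3R)-5-bromo-7-methoxy-2-(ArA)-2,3-dihydro-1-benzofuran-3-yl]methanol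
Product: 16 tert-butyl{[(2S,3R)-5-bromo-7-methoxy-2-(ArA)-2,3-dihydro-1-benzofuran-3-yl]methoxy}dimethylsilane
Conditions: TBSCl, imidazole, DMF, 0 °C → rt
Reagents that add atoms: tert-butyldimethylsilyl chloride CC(C)(C)[Si](C)(C)Cl
Why: Silylation of the primary alcohol, needed so that the later acyl chloride and diazoketone stages meet no free hydroxyl group.

Step 11
Reactants: 16 tert-butyl{[(2S,3R)-5-bromo-7-methoxy-2-(ArA)-2,3-dihydro-1-benzofuran-3-yl]methoxy}dimethylsilane; 17 (4-formylfuran-2-yl)boronic acid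
Product: 18 5-(DHB)furan-3-carbaldehyde
Conditions: Pd(OAc)2 (5 mol%), SPhos (10 mol%), K3PO4, THF/H2O (degassed), 50 °C
Reagents that add atoms: none
Why: Suzuki–Miyaura coupling in which the electron-rich biarylphosphine speeds oxidative addition of the electron-rich aryl bromide, so that coupling should outrun protodeboronation of the 2-furylboronic acid, which the formyl group also slows.

Step 12
Reactants: 19 methyl 2-[bis(2,2,2-trifluoroethoxy)phosphoryl]acetate; 20 tert-butyl(3-iodopropoxy)dimethylsilane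
Product: 21 methyl 2-[bis(2,2,2-trifluoroethoxy)phosphoryl]-5-(TBSO)pentanoate (racemic)
Conditions: NaH, DMF, 0 °C; then 20, rt → 45 °C
Reagents that add atoms: none
Why: SN2 C-alkylation of the stabilised phosphonoacetate anion by the primary iodide; a second alkylation is slowed by the hindered tertiary carbanion.

Step 13
Reactants: 18 5-(DHB)furan-3-carbaldehyde; 21 methyl 2-[bis(2,2,2-trifluoroethoxy)phosphoryl]-5-(TBSO)pentanoate
Product: 22 methyl (2Z)-5-(TBSO)-2-{[5-(DHB)furan-3-yl]methylidene}pentanoate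
Conditions: KN(SiMe3)2, 18-crown-6, THF, −78 °C; then 18, −78 °C
Reagents that add atoms: none
Why: Still–Gennari variant of the Horner–Wadsworth–Emmons olefination, in which the electron-poor trifluoroethyl phosphonate and the crown-separated potassium ion make elimination from the kinetic adduct fast, so the trisubstituted alkene should form with the furyl group cis to the ester (Z).

Step 14
Reactants: 22 methyl (2Z)-5-(TBSO)-2-{[5-(DHB)furan-3-yl]methylidene}pentanoate
Product: 23 (2Z)-5-(TBSO)-2-{[5-(DHB)furan-3-yl]methylidene}pentanoic acid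
Conditions: Me3SnOH, ClCH2CH2Cl, 80 °C; then cold 5% aq HCl wash
Reagents that add atoms: trimethyltin hydroxide C[Sn](C)(C)O
Why: Tin hydroxide-mediated ester cleavage under nearly neutral conditions, chosen over aqueous hydroxide so that the base-labile aryl silyl ether, the two alkyl silyl ethers and the Z alkene should all survive.

Step 15
Reactants: 23 (2Z)-5-(TBSO)-2-{[5-(DHB)furan-3-yl]methylidene}pentanoic acid
Product: 25 (3Z)-1-diazo-4-[5-(DHB)furan-3-yl]-3-[3-(TBSO)propyl]but-3-en-2-one, via acid chloride 24 (not isolated)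
Conditions: Me2C=C(Cl)NMe2, CH2Cl2, 0 °C → rt; then CH2N2 (excess), Et2O, 0 °C, dark
Reagents that add atoms: 1-chloro-N,N,2-trimethylprop-1-en-1-amine CC(C)=C(Cl)N(C)C (chlorine held only by intermediate 24); diazomethane C=[N+]=[N-]
Why: Acid chloride formation with the α-chloroenamine under neutral conditions (no HCl to cleave silyl ethers or isomerise the alkene), followed by acylation of diazomethane as in the first stage of an Arndt–Eistert sequence; a second equivalent of diazomethane takes up HCl, and the trisubstituted, donor-substituted alkene is a poor dipolarophile.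

Step 16
Reactants: 25 (3Z)-1-diazo-4-[5-(DHB)furan-3-yl]-3-[3-(TBSO)propyl]but-3-en-2-one
Product: 28 2-(DHB)-5-[3-(TBSO)propyl]-1-benzofuran-7-ol, via dienylketene 26 (not isolated), via cyclohexadienone 27 (not isolated)
Conditions: hν (365 nm), degassed toluene (0.005 M), rt; then 80 °C, dark
Reagents that add atoms: none
Why: Excitation of the diazoketone expels N2 with a 1,2-shift of the alkenyl carbon C5' from the carbonyl carbon to the diazo carbon (new C5'–C6' bond), giving dienylketene 26 in which the ketene C=C, the C4'=C5' alkene and the furan C4=C5 bond (later C3a'–C7a') form a cis-hexatriene. Thermal disrotatory 6π electrocyclisation then joins the ketene carbon to the furan α-carbon (C7'–C7a') and closes the six-membered carbocyclic ring E as 7aH-benzofuranone 27, which should enolise at once to the aromatic 7'-phenol 28. The closest known reaction type is the photochemical Wolff rearrangement of unsaturated α-diazoketones to vinyl- or dienylketenes followed by 6π closure to phenols, as in ketene-based aromatic annulations, including closures onto furan and thiophene rings. No stereocentre is created (C7a' is sp3 only in 27), and C2 and C3 of ring C lie outside the reacting chromophore. The step needs closure at the furan α-carbon, which is secured because only the furan C4=C5 bond completes the hexatriene and only that closure gives an aromatic benzofuran; it also needs the furyl group cis to the ketenyl group, which the Z-olefination of step 13 installs and photoisomerisation under the irradiation should replenish. High dilution and the exclusion of water, alcohols and amines keep the ketene from dimerising or being trapped before it cyclises.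

Step 17
Reactants: 28 2-(DHB)-5-[3-(TBSO)propyl]-1-benzofuran-7-ol
Product: 29 2-(DHB)-7-methoxy-5-[3-(TBSO)propyl]-1-benzofuran
Conditions: MeI, K2CO3, acetone, 40 °C
Reagents that add atoms: iodomethane CI
Why: Williamson O-methylation of the only free phenol; anhydrous carbonate in acetone should leave the aryl silyl ether of ring A intact, so that ring A is not methylated.

Step 18
Reactants: 29 2-(DHB)-7-methoxy-5-[3-(TBSO)propyl]-1-benzofuran
Product: 30 4-[(2S,3R)-3-(hydroxymethyl)-5-[5-(3-hydroxypropyl)-7-methoxy-1-benzofuran-2-yl]-7-methoxy-2,3-dihydro-1-benzofuran-2-yl]-2-methoxyphenol (CNP0308311.1)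
Conditions: Bu4NF, AcOH, THF, 0 °C → rt
Reagents that add atoms: none
Why: Fluoride-mediated cleavage of the three silyl ethers, buffered with acetic acid so that the freed para-hydroxyphenyl group does not open ring C through a quinone methide; no stereocentre is touched.

## Compound list

1 | vanillin (4-hydroxy-3-methoxybenzaldehyde) | COc1cc(C=O)ccc1O | starting material
2 | 3-methoxy-4-[(triisopropylsilyl)oxy]benzaldehyde | COc1cc(C=O)ccc1O[Si](C(C)C)(C(C)C)C(C)C | intermediate
3 | 5-bromo-2-hydroxy-3-methoxybenzaldehyde | COc1cc(Br)cc(C=O)c1O | starting material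
4 | 2-(allyloxy)-5-bromo-3-methoxybenzaldehyde | COc1cc(Br)cc(C=O)c1OCC=C | intermediate
5 | 1-(allyloxy)-4-bromo-2-methoxy-6-[2-(methylsulfanyl)-2-(methylsulfinyl)ethenyl]benzene (alkene isomers; racemic at sulfur) | COc1cc(Br)cc(C=C(SC)S(C)=O)c1OCC=C | intermediate
6 | ethyl 2-[2-(allyloxy)-5-bromo-3-methoxyphenyl]acetate (not isolated) | CCOC(=O)Cc1cc(Br)cc(OC)c1OCC=C | intermediate
7 | 2-[2-(allyloxy)-5-bromo-3-methoxyphenyl]acetic acid | OC(=O)Cc1cc(Br)cc(OC)c1OCC=C | intermediate
8 | (4S)-4-benzyl-1,3-oxazolidin-2-one | O=C1N[C@@H](Cc2ccccc2)CO1 | starting material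
9 | mixed anhydride of acid 7 with pivalic acid (not isolated) | CC(C)(C)C(=O)OC(=O)Cc1cc(Br)cc(OC)c1OCC=C | intermediate
10 | (4S)-3-{2-[2-(allyloxy)-5-bromo-3-methoxyphenyl]acetyl}-4-benzyl-1,3-oxazolidin-2-one | C=CCOc1c(OC)cc(Br)cc1CC(=O)N1C(=O)OC[C@@H]1Cc1ccccc1 | intermediate
11 | (Z)-dibutylboron enolate of imide 10 (not isolated) | CCCCB(CCCC)O/C(=C\c1cc(Br)cc(OC)c1OCC=C)N1C(=O)OC[C@@H]1Cc1ccccc1 | intermediate
12 | (4S)-3-[(2S,3S)-2-[2-(allyloxy)-5-bromo-3-methoxyphenyl]-3-hydroxy-3-{3-methoxy-4-[(triisopropylsilyl)oxy]phenyl}propanoyl]-4-benzyl-1,3-oxazolidin-2-one | COc1cc([C@@H](O)[C@@H](C(=O)N2C(=O)OC[C@@H]2Cc2ccccc2)c2cc(Br)cc(OC)c2OCC=C)ccc1O[Si](C(C)C)(C(C)C)C(C)C | intermediate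
13 | (1S,2R)-2-[2-(allyloxy)-5-bromo-3-methoxyphenyl]-1-{3-methoxy-4-[(triisopropylsilyl)oxy]phenyl}propane-1,3-diol | COc1cc([C@@H](O)[C@@H](CO)c2cc(Br)cc(OC)c2OCC=C)ccc1O[Si](C(C)C)(C(C)C)C(C)C | intermediate
14 | (1S,2R)-2-(5-bromo-2-hydroxy-3-methoxyphenyl)-1-{3-methoxy-4-[(triisopropylsilyl)oxy]phenyl}propane-1,3-diol | COc1cc([C@@H](O)[C@@H](CO)c2cc(Br)cc(OC)c2O)ccc1O[Si](C(C)C)(C(C)C)C(C)C | intermediate
15 | [(2S,3R)-5-bromo-7-methoxy-2-{3-methoxy-4-[(triisopropylsilyl)oxy]phenyl}-2,3-dihydro-1-benzofuran-3-yl]methanol | COc1cc([C@H]2Oc3c(OC)cc(Br)cc3[C@@H]2CO)ccc1O[Si](C(C)C)(C(C)C)C(C)C | intermediate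
16 | tert-butyl{[(2S,3R)-5-bromo-7-methoxy-2-{3-methoxy-4-[(triisopropylsilyl)oxy]phenyl}-2,3-dihydro-1-benzofuran-3-yl]methoxy}dimethylsilane | COc1cc([C@H]2Oc3c(OC)cc(Br)cc3[C@@H]2CO[Si](C)(C)C(C)(C)C)ccc1O[Si](C(C)C)(C(C)C)C(C)C | intermediate
17 | (4-formylfuran-2-yl)boronic acid | O=Cc1coc(B(O)O)c1 | starting material
18 | 5-(DHB)furan-3-carbaldehyde | COc1cc([C@H]2Oc3c(OC)cc(-c4cc(C=O)co4)cc3[C@@H]2CO[Si](C)(C)C(C)(C)C)ccc1O[Si](C(C)C)(C(C)C)C(C)C | intermediate
19 | methyl 2-[bis(2,2,2-trifluoroethoxy)phosphoryl]acetate | COC(=O)CP(=O)(OCC(F)(F)F)OCC(F)(F)F | starting material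
20 | tert-butyl(3-iodopropoxy)dimethylsilane | CC(C)(C)[Si](C)(C)OCCCI | starting material
21 | methyl 2-[bis(2,2,2-trifluoroethoxy)phosphoryl]-5-[(tert-butyldimethylsilyl)oxy]pentanoate (racemic) | COC(=O)C(CCCO[Si](C)(C)C(C)(C)C)P(=O)(OCC(F)(F)F)OCC(F)(F)F | intermediate
22 | methyl (2Z)-5-(TBSO)-2-{[5-(DHB)furan-3-yl]methylidene}pentanoate | COc1cc([C@H]2Oc3c(OC)cc(-c4cc(/C=C(/CCCO[Si](C)(C)C(C)(C)C)C(=O)OC)co4)cc3[C@@H]2CO[Si](C)(C)C(C)(C)C)ccc1O[Si](C(C)C)(C(C)C)C(C)C | intermediate
23 | (2Z)-5-(TBSO)-2-{[5-(DHB)furan-3-yl]methylidene}pentanoic acid | COc1cc([C@H]2Oc3c(OC)cc(-c4cc(/C=C(/CCCO[Si](C)(C)C(C)(C)C)C(=O)O)co4)cc3[C@@H]2CO[Si](C)(C)C(C)(C)C)ccc1O[Si](C(C)C)(C(C)C)C(C)C | intermediate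
24 | (2Z)-5-(TBSO)-2-{[5-(DHB)furan-3-yl]methylidene}pentanoyl chloride (not isolated) | COc1cc([C@H]2Oc3c(OC)cc(-c4cc(/C=C(/CCCO[Si](C)(C)C(C)(C)C)C(=O)Cl)co4)cc3[C@@H]2CO[Si](C)(C)C(C)(C)C)ccc1O[Si](C(C)C)(C(C)C)C(C)C | intermediate
25 | (3Z)-1-diazo-4-[5-(DHB)furan-3-yl]-3-[3-(TBSO)propyl]but-3-en-2-one | COc1cc([C@H]2Oc3c(OC)cc(-c4cc(/C=C(/CCCO[Si](C)(C)C(C)(C)C)C(=O)C=[N+]=[N-])co4)cc3[C@@H]2CO[Si](C)(C)C(C)(C)C)ccc1O[Si](C(C)C)(C(C)C)C(C)C | intermediate
26 | (3Z)-4-[5-(DHB)furan-3-yl]-3-[3-(TBSO)propyl]buta-1,3-dien-1-one (dienylketene, not isolated) | COc1cc([C@H]2Oc3c(OC)cc(-c4cc(/C=C(/CCCO[Si](C)(C)C(C)(C)C)C=C=O)co4)cc3[C@@H]2CO[Si](C)(C)C(C)(C)C)ccc1O[Si](C(C)C)(C(C)C)C(C)C | intermediate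
27 | 2-(DHB)-5-[3-(TBSO)propyl]-1-benzofuran-7(7aH)-one (both C7a epimers, not isolated) | COc1cc([C@H]2Oc3c(OC)cc(C4=CC5=CC(CCCO[Si](C)(C)C(C)(C)C)=CC(=O)C5O4)cc3[C@@H]2CO[Si](C)(C)C(C)(C)C)ccc1O[Si](C(C)C)(C(C)C)C(C)C | intermediate
28 | 2-(DHB)-5-[3-(TBSO)propyl]-1-benzofuran-7-ol | COc1cc([C@H]2Oc3c(OC)cc(-c4cc5cc(CCCO[Si](C)(C)C(C)(C)C)cc(O)c5o4)cc3[C@@H]2CO[Si](C)(C)C(C)(C)C)ccc1O[Si](C(C)C)(C(C)C)C(C)C | intermediate
29 | 2-(DHB)-7-methoxy-5-[3-(TBSO)propyl]-1-benzofuran | COc1cc([C@H]2Oc3c(OC)cc(-c4cc5cc(CCCO[Si](C)(C)C(C)(C)C)cc(OC)c5o4)cc3[C@@H]2CO[Si](C)(C)C(C)(C)C)ccc1O[Si](C(C)C)(C(C)C)C(C)C | intermediate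
30 | 4-[(2S,3R)-3-(hydroxymethyl)-5-[5-(3-hydroxypropyl)-7-methoxy-1-benzofuran-2-yl]-7-methoxy-2,3-dihydro-1-benzofuran-2-yl]-2-methoxyphenol | COc1cc([C@H]2Oc3c(OC)cc(-c4cc5cc(CCCO)cc(OC)c5o4)cc3[C@@H]2CO)ccc1O | target

## Step count and risks

Total step count: 18. Longest linear sequence: 16 steps (3 → 30 through steps 2–11 and 13–18).

Steps most likely to fail:

Step 16. The photogenerated ketene may dimerise or be intercepted before it reaches the cyclisation geometry, the excited diazoketone may react through carbene-type pathways on the furan, and the extended aryl–furan chromophore may absorb competitively and slow the Wolff step. The fallback sets out from 25 and comes back at 28; it closes ring E thermally by the classical acetic anhydride benzannulation of a 4-arylbut-3-enoic acid. Silver benzoate-catalysed Wolff rearrangement of 25 in methanol in the dark (PhCO2Ag, Et3N, MeOH, rt; Arndt–Eistert homologation) should trap the ketene as methyl (3Z)-4-[5-(DHB)furan-3-yl]-3-[3-(TBSO)propyl]but-3-enoate F1. Me3SnOH in 1,2-dichloroethane at 80 °C should give (3Z)-4-[5-(DHB)furan-3-yl]-3-[3-(TBSO)propyl]but-3-enoic acid F2. Heating F2 with Ac2O and NaOAc at 120 °C forms the mixed anhydride, which should cyclise onto the furan α-carbon and be acetylated to 2-(DHB)-5-[3-(TBSO)propyl]-1-benzofuran-7-yl acetate F3. K2CO3 in MeOH at 0 °C then removes the acetate and returns phenol 28.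

Step 15. Diazomethane may add as a dipole across the conjugated alkene, the Z alkene may isomerise during acyl activation, and adventitious HCl may strip a silyl ether. The fallback sets out from 23 and comes back at 25; it uses neither an acyl chloride nor diazomethane. Coupling of 23 with N,O-dimethylhydroxylamine hydrochloride (EDC·HCl, HOBt, iPr2NEt, CH2Cl2) should give (2Z)-N-methoxy-N-methyl-5-(TBSO)-2-{[5-(DHB)furan-3-yl]methylidene}pentanamide F4. MeMgBr in THF at 0 °C should convert F4 into (3Z)-4-[5-(DHB)furan-3-yl]-3-[3-(TBSO)propyl]but-3-en-2-one F5. Kinetic enolisation of the methyl group (LiN(SiMe3)2, THF, −78 °C) and trifluoroacetylation with CF3CO2CH2CF3 give (5Z)-1,1,1-trifluoro-6-[5-(DHB)furan-3-yl]-5-[3-(TBSO)propyl]hex-5-ene-2,4-dione F6, which is not isolated. Treatment of F6 with MsN3, Et3N and H2O in MeCN (detrifluoroacetylative diazo transfer) should deliver 25.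

Step 13. The Z-selectivity may erode with the α-branched phosphonate, and addition to the electron-rich heteroaryl aldehyde may be slow at −78 °C. The fallback sets out from 18 and comes back at 22; it sets the geometry after the olefination instead of during it. Trimethyl phosphonoacetate is alkylated with 20 (NaH, DMF) to methyl 2-(dimethoxyphosphoryl)-5-(TBSO)pentanoate F7. A classical Horner–Wadsworth–Emmons reaction of F7 with 18 (NaH, THF, 0 °C → rt) should give mainly methyl (2E)-5-(TBSO)-2-{[5-(DHB)furan-3-yl]methylidene}pentanoate F8. Triplet-sensitised alkene isomerisation of F8 (Ir(ppy)3, 450 nm, MeCN, rt) should then give a photostationary mixture from which 22 is separated and the E isomer recycled.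

Further compounds
F1 | step 16 | methyl (3Z)-4-[5-(DHB)furan-3-yl]-3-[3-(TBSO)propyl]but-3-enoate | COc1cc([C@H]2Oc3c(OC)cc(-c4cc(/C=C(/CCCO[Si](C)(C)C(C)(C)C)CC(=O)OC)co4)cc3[C@@H]2CO[Si](C)(C)C(C)(C)C)ccc1O[Si](C(C)C)(C(C)C)C(C)C
F2 | step 16 | (3Z)-4-[5-(DHB)furan-3-yl]-3-[3-(TBSO)propyl]but-3-enoic acid | COc1cc([C@H]2Oc3c(OC)cc(-c4cc(/C=C(/CCCO[Si](C)(C)C(C)(C)C)CC(=O)O)co4)cc3[C@@H]2CO[Si](C)(C)C(C)(C)C)ccc1O[Si](C(C)C)(C(C)C)C(C)C
F3 | step 16 | 2-(DHB)-5-[3-(TBSO)propyl]-1-benzofuran-7-yl acetate | COc1cc([C@H]2Oc3c(OC)cc(-c4cc5cc(CCCO[Si](C)(C)C(C)(C)C)cc(OC(C)=O)c5o4)cc3[C@@H]2CO[Si](C)(C)C(C)(C)C)ccc1O[Si](C(C)C)(C(C)C)C(C)C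
F4 | step 15 | (2Z)-N-methoxy-N-methyl-5-(TBSO)-2-{[5-(DHB)furan-3-yl]methylidene}pentanamide | COc1cc([C@H]2Oc3c(OC)cc(-c4cc(/C=C(/CCCO[Si](C)(C)C(C)(C)C)C(=O)N(C)OC)co4)cc3[C@@H]2CO[Si](C)(C)C(C)(C)C)ccc1O[Si](C(C)C)(C(C)C)C(C)C
F5 | step 15 | (3Z)-4-[5-(DHB)furan-3-yl]-3-[3-(TBSO)propyl]but-3-en-2-one | COc1cc([C@H]2Oc3c(OC)cc(-c4cc(/C=C(/CCCO[Si](C)(C)C(C)(C)C)C(C)=O)co4)cc3[C@@H]2CO[Si](C)(C)C(C)(C)C)ccc1O[Si](C(C)C)(C(C)C)C(C)C
F6 | step 15 | (5Z)-1,1,1-trifluoro-6-[5-(DHB)furan-3-yl]-5-[3-(TBSO)propyl]hex-5-ene-2,4-dione | COc1cc([C@H]2Oc3c(OC)cc(-c4cc(/C=C(/CCCO[Si](C)(C)C(C)(C)C)C(=O)CC(=O)C(F)(F)F)co4)cc3[C@@H]2CO[Si](C)(C)C(C)(C)C)ccc1O[Si](C(C)C)(C(C)C)C(C)C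
F7 | step 13 | methyl 2-(dimethoxyphosphoryl)-5-[(tert-butyldimethylsilyl)oxy]pentanoate | COC(=O)C(CCCO[Si](C)(C)C(C)(C)C)P(=O)(OC)OC
F8 | step 13 | methyl (2E)-5-(TBSO)-2-{[5-(DHB)furan-3-yl]methylidene}pentanoate | COc1cc([C@H]2Oc3c(OC)cc(-c4cc(/C=C(\CCCO[Si](C)(C)C(C)(C)C)C(=O)OC)co4)cc3[C@@H]2CO[Si](C)(C)C(C)(C)C)ccc1O[Si](C(C)C)(C(C)C)C(C)C
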